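**Retrosynthetic overview**

1. Feature: the spiro carbon C2 of the benzofuran-3(2H)-one (ring O1–C2–C3–C3a–C7a) is bonded both to O1 and to the carbonyl carbon C3, and also to C8 of the flavonol and to the hemiketal carbon. O1 and C3 correspond to the hydroxyl oxygen and the formyl carbon of a 4,6-dioxygenated salicylaldehyde.
2. Last disconnection: the hemiketal ring (flavonol O7, C7, C8, spiro C2, hemiketal carbon) opens to a free 7-OH and a 2-aroyl ketone, and the C3 ketone is traced back to a carbinol.
3. Key disconnection: O1–C2 and C2–C3 are cut together, giving an α-(flavonol-8-yl) α-diazo aryl ketone (carbene carbon = C2) and 2-hydroxy-4,6-bis(benzyloxy)benzaldehyde, joined in a [4+1] annulation by carbene O–H insertion with aldol capture.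
4. The diazo ketone comes from an 8-iodoflavonol by Pd α-arylation of 4'-benzyloxyacetophenone and diazo transfer. O7 sits ortho to the carbene carbon and is carried as a tert-butyl ether, because a benzyl ether there would place a C–H bond 1,5 to the carbene; it is set apart from the other oxygens of kaempferol by selective 7-O-deacetylation.
5. Ring order: the chromone and its aryl rings come with kaempferol, the benzofuranone ring is closed in the key step, and the hemiketal furan ring closes last, when O7 is freed.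

Key step: step 9

Assumption 1: the hemiketal equilibrates by ring–chain tautomerism, and the form of the target (O7 closed onto the aroyl carbon, C8' R, its OH on the side of the C3 carbonyl, its aryl on the side of O1) is taken as the thermodynamically preferred one.
Assumption 2: the hand of the phosphoric acid that leads to (2S) cannot be predicted with certainty; (R)-TRIP is written, and its antipode is used if a first run shows the opposite sense.

**Route**

Step 1
Reactants: 1 kaempferol
Product: 2 3,5,7,4'-tetra-O-acetylkaempferol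
Conditions: Ac2O, pyridine, DMAP (cat.), rt
Reagents that add atoms: acetic anhydride, CC(=O)OC(C)=O
Why: Exhaustive O-acylation of the four hydroxyl groups (nucleophilic acyl substitution with DMAP catalysis), which also acylates the chelated 5-OH.

Step 2
Reactants: 2 3,5,7,4'-tetra-O-acetylkaempferol
Product: 3 3,5,4'-tri-O-acetylkaempferol (7-OH free)
Conditions: PhSH, imidazole, NMP, 0 °C
Reagents that add atoms: none
Why: Thiolate-mediated transacylation is selective for the 7-acetate, the most activated aryl ester of a flavonoid peracetate because its phenoxide, para to the C4 carbonyl, is the best leaving group.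

Step 3
Reactants: 3 3,5,4'-tri-O-acetylkaempferol
Product: 4 3,5,4'-tri-O-acetyl-7-O-tert-butylkaempferol
Conditions: isobutene (excess), TfOH (cat.), CH2Cl2, −78 → −20 °C; Et3N quench
Reagents that add atoms: isobutene, CC(C)=C
Why: Acid-catalysed addition of the phenol to isobutene (tert-butyl ether formation by capture of the tert-butyl cation), in which the acetates survive and the acylated, carbonyl-deactivated ring A resists Friedel–Crafts alkylation at low temperature.

Step 4
Reactants: 4 3,5,4'-tri-O-acetyl-7-O-tert-butylkaempferol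
Product: 6 3,5,4'-tri-O-benzyl-7-O-tert-butylkaempferol, via 7-O-tert-butylkaempferol 5 (not isolated)
Conditions: K2CO3, MeOH, rt, Ar; evaporate; BnBr (4.5 equiv), K2CO3, DMF, 70 °C
Reagents that add atoms: benzyl bromide, BrCc1ccccc1
Why: Methanolysis of the three acetates (transesterification) followed by Williamson benzylation, with excess bromide and heat for the chelated 5-OH, while the tert-butyl ether is inert to base and exclusion of air protects the free flavonol.

Step 5
Reactants: 6 3,5,4'-tri-O-benzyl-7-O-tert-butylkaempferol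
Product: 7 3,5,4'-tri-O-benzyl-7-O-tert-butyl-8-iodokaempferol
Conditions: I2, AgOAc, CH2Cl2, rt, dark
Reagents that add atoms: iodine, II
Why: Electrophilic aromatic iodination by acetyl hypoiodite, which in fully O-alkylated 5,7-dioxygenated flavones goes to C8 (para to the 5-alkoxy group, next to the unsubstituted ring oxygen) and not to C6 (between two alkoxy groups), ring B and the benzyl rings being less activated.

Step 6
Reactants: 7 3,5,4'-tri-O-benzyl-7-O-tert-butyl-8-iodokaempferol; 8 4'-benzyloxyacetophenone (2 equiv)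
Product: 9 1-(4-benzyloxyphenyl)-2-(3,5,4'-tri-O-benzyl-7-O-tert-butylkaempferol-8-yl)ethanone
Conditions: Pd2(dba)3 (2.5 mol %), XPhos (6 mol %), K3PO4, toluene, 90 °C
Reagents that add atoms: none
Why: Buchwald–Hartwig-type Pd-catalysed α-arylation of a ketone (oxidative addition of C8–I, exchange with the potassium enolate of 8, C–C reductive elimination), where the bulky biaryl phosphine suits the di-ortho-substituted iodide, K3PO4 spares the chromone, and the excess of 8 with the crowding of the product should limit the reaction to monoarylation.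

Step 7
Reactants: 9 the 8-phenacyl flavonol
Product: 10 2-diazo-1-(4-benzyloxyphenyl)-2-(3,5,4'-tri-O-benzyl-7-O-tert-butylkaempferol-8-yl)ethanone
Conditions: p-ABSA, DBU, MeCN, 0 °C → rt
Reagents that add atoms: 4-acetamidobenzenesulfonyl azide (p-ABSA), CC(=O)Nc1ccc(cc1)S(=O)(=O)N=[N+]=[N-]
Why: Regitz diazo transfer, in which DBU deprotonates the methylene activated by aryl and aroyl groups and the enolate attacks the sulfonyl azide with loss of the sulfonamide, as is established for deoxybenzoins.

Step 8
Reactants: 11 2,4,6-trihydroxybenzaldehyde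
Product: 12 2-hydroxy-4,6-bis(benzyloxy)benzaldehyde
Conditions: BnBr (2.1 equiv), K2CO3, DMF, 0 °C → rt
Reagents that add atoms: benzyl bromide, BrCc1ccccc1
Why: Williamson etherification in which the 4-OH and one ortho OH react, while the remaining ortho OH is chelated to the formyl oxygen, is much less nucleophilic and stays free.

Step 9
Reactants: 10 the diazo ketone (added slowly); 12 2-hydroxy-4,6-bis(benzyloxy)benzaldehyde (1.5 equiv)
Product: 14 (2S,3R)-2-(4-benzyloxybenzoyl)-4,6-bis(benzyloxy)-2-(3,5,4'-tri-O-benzyl-7-O-tert-butylkaempferol-8-yl)-2,3-dihydrobenzofuran-3-ol (3-OH cis to the aroyl group), via aryloxy enol 13 (not isolated)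
Conditions: Rh2(OAc)4 (2 mol %), (R)-TRIP (10 mol %), 4 Å MS, CH2Cl2, 0 °C, 10 added over 2 h
Reagents that add atoms: none
Why: Rh2(OAc)4 converts 10 into a donor/acceptor rhodium carbene, the phenol oxygen of 12 adds to it, and the oxonium ylide passes its proton to the ketone oxygen to give the aryloxy enol 13, whose carbon attacks the ortho formyl group before tautomerisation to the ketone. The closest known reaction type is the Rh(II)/chiral phosphoric acid co-catalysed O–H insertion of aryl diazo carbonyl compounds with aldol-type trapping of the oxonium ylide, including its intramolecular form that gives 3-hydroxy-2,3-dihydrobenzofurans. The ring O1–C2–C3–C3a–C7a closes by a 5-(enolexo)-exo-trig aldol addition that forms C2–C3 after the intermolecular O1–C2 bond. C2 is set by the phosphoric acid, which holds the enol OH and the formyl oxygen in one hydrogen-bonded assembly and so selects the enol face; C3 is set relative to C2 by the same assembly, expected to place the 3-OH cis to the aroyl group, and is removed in step 10. The step needs O–H attack to outrun intramolecular reactions of the carbene and aldol capture to outrun the 1,2-proton shift: the tert-butyl ether at O7 has no C–H bond 1,5 to the carbene carbon (a benzyl ether there would give a dihydrobenzofuran by C–H insertion), slow addition of 10 suppresses azine and dimer formation, and the formyl group is held ortho to the new ether oxygen and activated by the acid.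

Step 10
Reactants: 14 the dihydrobenzofuranol
Product: 15 (R)-2-(4-benzyloxybenzoyl)-4,6-bis(benzyloxy)-2-(3,5,4'-tri-O-benzyl-7-O-tert-butylkaempferol-8-yl)benzofuran-3(2H)-one
Conditions: Dess–Martin periodinane, CH2Cl2, 0 °C → rt
Reagents that add atoms: none
Why: Dess–Martin oxidation of the benzylic secondary alcohol under non-basic conditions, which avoids retro-aldol opening of the β-hydroxy ketone and leaves the quaternary, non-enolisable C2 intact (the descriptor changes from S to R only because the priorities change).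

Step 11
Reactants: 15 the 2-aroylbenzofuranone
Product: 17 hexa-O-benzyl ether of the target with free hemiketal OH (2S,8'R; benzyl on O4 and O6 of the benzofuranone, on O3' and O5' of the furochromenone and on both 4-hydroxyphenyl groups), via 7-hydroxy diketone 16 (not isolated)
Conditions: TFA–CH2Cl2 (1:4), 0 °C → rt
Reagents that add atoms: none
Why: Acidolysis of the aryl tert-butyl ether (E1 loss of isobutene) frees the 7-OH, which adds to the adjacent aroyl carbonyl in a 5-exo-trig hemiketalisation, the new hemiketal centre being set relative to C2 under thermodynamic control through reversible ring opening in the acid.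

Step 12
Reactants: 17 the hexa-O-benzyl hemiketal
Product: 18 (2S,8'R)-3',4,5',6,8'-pentahydroxy-2',8'-bis(4-hydroxyphenyl)-3H,4'H,8'H-spiro[benzofuran-2,9'-furo[2,3-h]chromene]-3,4'-dione (CNP0283000.1)
Conditions: H2 (1 atm), 10% Pd/C, THF–EtOAc, rt
Reagents that add atoms: none
Why: Catalytic hydrogenolysis of the six aryl benzyl ethers under neutral conditions in a non-nucleophilic solvent, which should leave the aryl ketones, the flavonol C2=C3 bond, the quaternary spiro centre and the hemiketal in place, the hemiketal centre staying at its equilibrium configuration.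

**Compound list**

1 | kaempferol | O=c1c(O)c(-c2ccc(O)cc2)oc2cc(O)cc(O)c12 | starting material
2 | 3,5,7,4'-tetra-O-acetylkaempferol | O=c1c(OC(C)=O)c(-c2ccc(OC(C)=O)cc2)oc2cc(OC(C)=O)cc(OC(C)=O)c12 | intermediate
3 | 3,5,4'-tri-O-acetylkaempferol (7-OH free) | O=c1c(OC(C)=O)c(-c2ccc(OC(C)=O)cc2)oc2cc(O)cc(OC(C)=O)c12 | intermediate
4 | 3,5,4'-tri-O-acetyl-7-O-tert-butylkaempferol | O=c1c(OC(C)=O)c(-c2ccc(OC(C)=O)cc2)oc2cc(OC(C)(C)C)cc(OC(C)=O)c12 | intermediate
5 | 7-O-tert-butylkaempferol (not isolated) | O=c1c(O)c(-c2ccc(O)cc2)oc2cc(OC(C)(C)C)cc(O)c12 | intermediate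
6 | 3,5,4'-tri-O-benzyl-7-O-tert-butylkaempferol | O=c1c(OCc2ccccc2)c(-c2ccc(OCc3ccccc3)cc2)oc2cc(OC(C)(C)C)cc(OCc3ccccc3)c12 | intermediate
7 | 3,5,4'-tri-O-benzyl-7-O-tert-butyl-8-iodokaempferol | O=c1c(OCc2ccccc2)c(-c2ccc(OCc3ccccc3)cc2)oc2c(I)c(OC(C)(C)C)cc(OCc3ccccc3)c12 | intermediate
8 | 4'-benzyloxyacetophenone | CC(=O)c1ccc(OCc2ccccc2)cc1 | starting material
9 | 1-(4-benzyloxyphenyl)-2-(3,5,4'-tri-O-benzyl-7-O-tert-butylkaempferol-8-yl)ethanone | O=C(Cc1c(OC(C)(C)C)cc(OCc2ccccc2)c2c(=O)c(OCc3ccccc3)c(-c3ccc(OCc4ccccc4)cc3)oc12)c1ccc(OCc2ccccc2)cc1 | intermediate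
10 | 2-diazo-1-(4-benzyloxyphenyl)-2-(3,5,4'-tri-O-benzyl-7-O-tert-butylkaempferol-8-yl)ethanone | [N-]=[N+]=C(C(=O)c1ccc(OCc2ccccc2)cc1)c1c(OC(C)(C)C)cc(OCc2ccccc2)c2c(=O)c(OCc3ccccc3)c(-c3ccc(OCc4ccccc4)cc3)oc12 | intermediate
11 | 2,4,6-trihydroxybenzaldehyde | O=Cc1c(O)cc(O)cc1O | starting material
12 | 2-hydroxy-4,6-bis(benzyloxy)benzaldehyde | O=Cc1c(O)cc(OCc2ccccc2)cc1OCc1ccccc1 | intermediate
13 | aryloxy enol (tautomer of the oxonium ylide; enol geometry not defined; not isolated): 2-[2-(4-benzyloxyphenyl)-2-hydroxy-1-(3,5,4'-tri-O-benzyl-7-O-tert-butylkaempferol-8-yl)ethenyloxy]-4,6-bis(benzyloxy)benzaldehyde | O=Cc1c(OCc2ccccc2)cc(OCc2ccccc2)cc1OC(=C(O)c1ccc(OCc2ccccc2)cc1)c1c(OC(C)(C)C)cc(OCc2ccccc2)c2c(=O)c(OCc3ccccc3)c(-c3ccc(OCc4ccccc4)cc3)oc12 | intermediate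
14 | (2S,3R)-2-(4-benzyloxybenzoyl)-4,6-bis(benzyloxy)-2-(3,5,4'-tri-O-benzyl-7-O-tert-butylkaempferol-8-yl)-2,3-dihydrobenzofuran-3-ol | O[C@@H]1c2c(OCc3ccccc3)cc(OCc3ccccc3)cc2O[C@@]1(C(=O)c1ccc(OCc2ccccc2)cc1)c1c(OC(C)(C)C)cc(OCc2ccccc2)c2c(=O)c(OCc3ccccc3)c(-c3ccc(OCc4ccccc4)cc3)oc12 | intermediate
15 | (R)-2-(4-benzyloxybenzoyl)-4,6-bis(benzyloxy)-2-(3,5,4'-tri-O-benzyl-7-O-tert-butylkaempferol-8-yl)benzofuran-3(2H)-one | O=C1c2c(OCc3ccccc3)cc(OCc3ccccc3)cc2O[C@@]1(C(=O)c1ccc(OCc2ccccc2)cc1)c1c(OC(C)(C)C)cc(OCc2ccccc2)c2c(=O)c(OCc3ccccc3)c(-c3ccc(OCc4ccccc4)cc3)oc12 | intermediate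
16 | (R)-2-(4-benzyloxybenzoyl)-4,6-bis(benzyloxy)-2-(3,5,4'-tri-O-benzylkaempferol-8-yl)benzofuran-3(2H)-one, 7-OH free (not isolated) | O=C1c2c(OCc3ccccc3)cc(OCc3ccccc3)cc2O[C@@]1(C(=O)c1ccc(OCc2ccccc2)cc1)c1c(O)cc(OCc2ccccc2)c2c(=O)c(OCc3ccccc3)c(-c3ccc(OCc4ccccc4)cc3)oc12 | intermediate
17 | (2S,8'R)-hexa-O-benzyl ether of the target: 4,6,3',5'-tetrakis(benzyloxy)-2',8'-bis(4-benzyloxyphenyl)-8'-hydroxy-spiro[benzofuran-2,9'-furo[2,3-h]chromene]-3,4'-dione | O=C1c2c(OCc3ccccc3)cc(OCc3ccccc3)cc2O[C@@]12c1c(cc(OCc3ccccc3)c3c(=O)c(OCc4ccccc4)c(-c4ccc(OCc5ccccc5)cc4)oc13)O[C@]2(O)c1ccc(OCc2ccccc2)cc1 | intermediate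
18 | (2S,8'R)-3',4,5',6,8'-pentahydroxy-2',8'-bis(4-hydroxyphenyl)-3H,4'H,8'H-spiro[benzofuran-2,9'-furo[2,3-h]chromene]-3,4'-dione (CNP0283000.1) | O=C1c2c(O)cc(O)cc2O[C@@]12c1c(cc(O)c3c(=O)c(O)c(-c4ccc(O)cc4)oc13)O[C@]2(O)c1ccc(O)cc1 | target

**Step count and risks**

Total step count: 12. Longest linear sequence: 11 steps (steps 1–7 and 9–12 from kaempferol); step 8 is a one-step side branch.

Step 9. The carbene may be consumed without ring closure (O–H insertion followed by proton shift, azine formation, or slow attack at the crowded carbene carbon), and the acid may give poor facial control at C2. The fallback avoids the carbene with a Rap–Stoermer-type sequence and sets out from ketone 9 and aldehyde 12. Ketone 9 is brominated (PhNMe3Br3, THF, 0 °C) to the racemic α-bromo ketone F1. Etherification of F1 with the phenoxide of 12 (K2CO3, DMF, rt → 50 °C) is followed in the same flask by intramolecular aldol addition, giving the racemic dihydrobenzofuranol F2 as a mixture of C3 epimers. Dess–Martin oxidation removes the C3 centre and gives the racemic diketone F3. Preparative chromatography on a chiral stationary phase separates (R)-diketone 15 from the (S)-enantiomer F4, and the route is rejoined at 15.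

Step 6. Oxidative addition and reductive elimination at the di-ortho-substituted, electron-rich iodide may be slow, so that protodeiodination competes, and the base may open the chromone. The fallback builds the phenacyl group in stages and sets out from iodide 7. Stille coupling with allyltributylstannane (Pd(PPh3)4, toluene, 100 °C) gives the 8-allyl flavonol F5. Lemieux–Johnson cleavage (OsO4 cat., NaIO4, 2,6-lutidine, dioxane–H2O) gives the arylacetaldehyde F6. Addition of 4-benzyloxyphenylmagnesium bromide (THF, −78 °C) gives the racemic carbinol F7. Dess–Martin oxidation of F7 returns to the route at ketone 9.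

Step 12. Hydrogenolysis may stop short of removing all six benzyl groups, or may go too far by reducing the C3 ketone or cleaving the benzylic hemiketal C–O bond. The fallback changes the mode of debenzylation from hydrogenolysis to Lewis-acid cleavage: BCl3 with pentamethylbenzene as cation scavenger (CH2Cl2, −78 °C), then aqueous work-up, which restores the hemiketal. It sets out from 17 and arrives directly at 18 without a new compound (F0).

**Further compounds**

F1 | step 9 | 2-bromo-1-(4-benzyloxyphenyl)-2-(3,5,4'-tri-O-benzyl-7-O-tert-butylkaempferol-8-yl)ethanone (racemic) | O=C(C(Br)c1c(OC(C)(C)C)cc(OCc2ccccc2)c2c(=O)c(OCc3ccccc3)c(-c3ccc(OCc4ccccc4)cc3)oc12)c1ccc(OCc2ccccc2)cc1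
F2 | step 9 | racemic 2-(4-benzyloxybenzoyl)-4,6-bis(benzyloxy)-2-(3,5,4'-tri-O-benzyl-7-O-tert-butylkaempferol-8-yl)-2,3-dihydrobenzofuran-3-ol (mixture of C3 epimers) | OC1c2c(OCc3ccccc3)cc(OCc3ccccc3)cc2OC1(C(=O)c1ccc(OCc2ccccc2)cc1)c1c(OC(C)(C)C)cc(OCc2ccccc2)c2c(=O)c(OCc3ccccc3)c(-c3ccc(OCc4ccccc4)cc3)oc12
F3 | step 9 | racemic 2-(4-benzyloxybenzoyl)-4,6-bis(benzyloxy)-2-(3,5,4'-tri-O-benzyl-7-O-tert-butylkaempferol-8-yl)benzofuran-3(2H)-one | O=C1c2c(OCc3ccccc3)cc(OCc3ccccc3)cc2OC1(C(=O)c1ccc(OCc2ccccc2)cc1)c1c(OC(C)(C)C)cc(OCc2ccccc2)c2c(=O)c(OCc3ccccc3)c(-c3ccc(OCc4ccccc4)cc3)oc12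
F4 | step 9 | (S)-enantiomer of 15 (separated and set aside) | O=C1c2c(OCc3ccccc3)cc(OCc3ccccc3)cc2O[C@]1(C(=O)c1ccc(OCc2ccccc2)cc1)c1c(OC(C)(C)C)cc(OCc2ccccc2)c2c(=O)c(OCc3ccccc3)c(-c3ccc(OCc4ccccc4)cc3)oc12
F5 | step 6 | 8-allyl-3,5,4'-tri-O-benzyl-7-O-tert-butylkaempferol | C=CCc1c(OC(C)(C)C)cc(OCc2ccccc2)c2c(=O)c(OCc3ccccc3)c(-c3ccc(OCc4ccccc4)cc3)oc12
F6 | step 6 | 2-(3,5,4'-tri-O-benzyl-7-O-tert-butylkaempferol-8-yl)acetaldehyde | O=CCc1c(OC(C)(C)C)cc(OCc2ccccc2)c2c(=O)c(OCc3ccccc3)c(-c3ccc(OCc4ccccc4)cc3)oc12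
F7 | step 6 | 1-(4-benzyloxyphenyl)-2-(3,5,4'-tri-O-benzyl-7-O-tert-butylkaempferol-8-yl)ethanol (racemic) | OC(Cc1c(OC(C)(C)C)cc(OCc2ccccc2)c2c(=O)c(OCc3ccccc3)c(-c3ccc(OCc4ccccc4)cc3)oc12)c1ccc(OCc2ccccc2)cc1
F0 | step 12 | none | none
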